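Bleochrin B is cut on ring B at two neighbouring bonds: C1'–Cβ of the two-carbon bridge and C6'–CH2 of the benzyl arm. Both are made in one palladium–norbornene relay (Catellani reaction) that joins 1-(benzyloxy)-3-iodobenzene, 4-(benzyloxy)benzyl chloride and a hexasubstituted ring A styrene: the benzyl enters at C6' by ortho C–H alkylation, then C1' is coupled to the terminal vinyl carbon by Heck reaction. The step exploits the adjacency of the C1' and C6' carbon substituents and the C3' oxygen, which shields C2'. The styrene, with three benzyl arms and the methoxy group in place, comes from 3-bromo-5-methoxyphenol by Friedel–Crafts benzylation, O-benzylation and vinylation; one hydrogenation then gives the target.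

Key step: step 6

Remarks on the chemistry (assumptions):
- Stilbene 10 carries six benzyl ethers: three on the ring A benzyl arms, one on the ring A oxygen, one on the ring B oxygen and one on the ring B benzyl arm. It is a hexa-O-benzyl compound, and step 7 must cleave six O–benzyl bonds.
- The ring A methoxy group is brought in with commercial 3-bromo-5-methoxyphenol, so no statistical mono-methylation of a symmetrical resorcinol is needed.
- Ring A takes up three 4-(benzyloxy)benzyl groups in step 2. Two are delivered by the symmetrical ether 3 and the third by alcohol 1, so the equation of step 2 is 4 + 3 + 1 → 5 + 2 H2O. Ether 3 releases only one molecule of water for two benzylations, which should keep the acidic fluoroalcohol medium dry and the standing concentration of free benzylic alcohol low.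
- The mono- and dibenzylated phenols of step 2 are regioisomer mixtures that converge on 5. They, and the catalyst-bound organopalladium species of steps 4 and 6, are not numbered.

Step 1
Reactants: 1 4-(benzyloxy)benzyl alcohol; 2 4-(benzyloxy)benzyl chloride
Product: 3 bis[4-(benzyloxy)benzyl] ether
Conditions: 50% aq NaOH, n-Bu4NHSO4 (5 mol%), toluene, rt
Reagents that add atoms: none
Why: Williamson ether synthesis under phase-transfer conditions, in which the alkoxide of the primary benzylic alcohol 1 should displace chloride from the activated benzylic chloride 2, and any 2 that is hydrolysed only gives more 1 and hence the same ether.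

Step 2
Reactants: 1 4-(benzyloxy)benzyl alcohol; 3 bis[4-(benzyloxy)benzyl] ether; 4 3-bromo-5-methoxyphenol
Product: 5 3-bromo-2,4,6-tris[4-(benzyloxy)benzyl]-5-methoxyphenol
Conditions: TsOH·H2O (10 mol%), HFIP/CH2Cl2, slow addition of 3 (1.1 equiv) and 1 (1.1 equiv), 0 °C to 40 °C
Reagents that add atoms: none
Why: Acid-catalysed Friedel–Crafts benzylation, in which ether 3 ionises to an alkoxy-stabilised benzylic cation and alcohol 1, alcohol 1 ionises in turn, and the three cations so formed should attack C2, C4 and C6 of phenol 4, each ortho or para to both oxygen substituents, while reversible O-alkylation under acid funnels the mixture to the C-tribenzylated phenol.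

Step 3
Reactants: 5 3-bromo-2,4,6-tris[4-(benzyloxy)benzyl]-5-methoxyphenol
Product: 6 1-(benzyloxy)-3-bromo-2,4,6-tris[4-(benzyloxy)benzyl]-5-methoxybenzene
Conditions: BnBr, K2CO3, DMF, 60 °C
Reagents that add atoms: benzyl bromide, BrCc1ccccc1
Why: Williamson ether synthesis, in which the phenoxide of 5, although flanked by two benzyl arms, should be alkylated by the unhindered primary bromide in a polar aprotic solvent while the aryl bromide and the ethers stay inert.

Step 4
Reactants: 6 1-(benzyloxy)-3-bromo-2,4,6-tris[4-(benzyloxy)benzyl]-5-methoxybenzene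
Product: 7 1-(benzyloxy)-2,4,6-tris[4-(benzyloxy)benzyl]-3-methoxy-5-vinylbenzene
Conditions: vinylboronic acid pinacol ester (2 equiv), Pd(OAc)2 (5 mol%), SPhos (10 mol%), K3PO4, toluene/H2O, 90 °C
Reagents that add atoms: vinylboronic acid pinacol ester (4,4,5,5-tetramethyl-2-vinyl-1,3,2-dioxaborolane), C=CB1OC(C)(C)C(C)(C)O1
Why: Suzuki–Miyaura coupling, for which the bulky electron-rich biaryl phosphine SPhos is chosen because it supports oxidative addition and reductive elimination at doubly ortho-substituted aryl bromides, and which leaves benzyl and methyl ethers untouched.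

Step 5
Reactants: 8 3-iodophenol
Product: 9 1-(benzyloxy)-3-iodobenzene
Conditions: BnBr, K2CO3, acetone, reflux
Reagents that add atoms: benzyl bromide, BrCc1ccccc1
Why: Williamson ether synthesis on an unhindered phenol, in which the aryl iodide is inert to carbonate and to benzyl bromide.

Step 6
Reactants: 2 4-(benzyloxy)benzyl chloride; 7 1-(benzyloxy)-2,4,6-tris[4-(benzyloxy)benzyl]-3-methoxy-5-vinylbenzene; 9 1-(benzyloxy)-3-iodobenzene
Product: 10 (E)-1-(benzyloxy)-2,4,6-tris[4-(benzyloxy)benzyl]-3-methoxy-5-{2-[5-(benzyloxy)-2-(4-(benzyloxy)benzyl)phenyl]vinyl}benzene (hexa-O-benzyl stilbene)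
Conditions: Pd(OAc)2 (10 mol%), tri(2-furyl)phosphine (20 mol%), norbornene (2 equiv), Cs2CO3 (3 equiv), DME/MeCN, 85 °C, argon, sealed vessel; 7 (1 equiv), 9 (1.5 equiv), 2 (2 equiv)
Reagents that add atoms: none
Why: Zerovalent palladium formed from Pd(OAc)2 and tri(2-furyl)phosphine inserts into the carbon–iodine bond of 9, norbornene inserts syn into the aryl–palladium bond, and carbonate-assisted palladation of the C6' hydrogen gives the five-membered aryl–norbornyl palladacycle of divalent palladium. Oxidative addition of the benzylic chloride 2 raises the metal to tetravalent palladium and reductive elimination forms the C6'–CH2 bond; with C6' now substituted and C2' closed to a second palladation, β-carbon elimination expels norbornene and leaves an arylpalladium species at C1'. This species adds across the vinyl group of 7 with aryl delivery to the unhindered terminal carbon, and syn β-hydride elimination releases the (E)-stilbene 10 and returns zerovalent palladium. The closest known reaction type is the Catellani ortho-alkylation of aryl iodides with alkyl halides under Heck termination, of which benzylic chlorides are accepted electrophiles. No ring is closed and no stereocentre is created; the alkene geometry follows from syn insertion and syn elimination and is erased in step 7. The selectivity needed is mono-benzylation at C6' and not at C2', and Heck coupling at C1' only after that benzylation; the C3' benzyloxy group, which crowds C2', and the much faster insertion of strained norbornene compared with the twisted, doubly ortho-substituted styrene should secure both.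

Step 7
Reactants: 10 hexa-O-benzyl (E)-stilbene
Product: 11 bleochrin B, 2,4,6-tris(4-hydroxybenzyl)-3-{2-[5-hydroxy-2-(4-hydroxybenzyl)phenyl]ethyl}-5-methoxyphenol
Conditions: H2 (1 atm), 10% Pd/C, THF/MeOH, rt
Reagents that add atoms: none
Why: Heterogeneous catalytic hydrogenation should saturate the 1,2-disubstituted stilbene double bond and hydrogenolyse the six aryl benzyl ethers in the same operation, while the diarylmethane C–C bonds and the aryl methyl ether are stable to H2 over Pd/C.

Compound list
1 | 4-(benzyloxy)benzyl alcohol | OCc1ccc(OCc2ccccc2)cc1 | starting material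
2 | 4-(benzyloxy)benzyl chloride | ClCc1ccc(OCc2ccccc2)cc1 | starting material
3 | bis[4-(benzyloxy)benzyl] ether | O(Cc1ccc(OCc2ccccc2)cc1)Cc1ccc(OCc2ccccc2)cc1 | intermediate
4 | 3-bromo-5-methoxyphenol | COc1cc(O)cc(Br)c1 | starting material
5 | 3-bromo-2,4,6-tris[4-(benzyloxy)benzyl]-5-methoxyphenol | COc1c(Cc2ccc(OCc3ccccc3)cc2)c(O)c(Cc2ccc(OCc3ccccc3)cc2)c(Br)c1Cc1ccc(OCc2ccccc2)cc1 | intermediate
6 | 1-(benzyloxy)-3-bromo-2,4,6-tris[4-(benzyloxy)benzyl]-5-methoxybenzene | COc1c(Cc2ccc(OCc3ccccc3)cc2)c(OCc2ccccc2)c(Cc2ccc(OCc3ccccc3)cc2)c(Br)c1Cc1ccc(OCc2ccccc2)cc1 | intermediate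
7 | 1-(benzyloxy)-2,4,6-tris[4-(benzyloxy)benzyl]-3-methoxy-5-vinylbenzene | COc1c(Cc2ccc(OCc3ccccc3)cc2)c(OCc2ccccc2)c(Cc2ccc(OCc3ccccc3)cc2)c(C=C)c1Cc1ccc(OCc2ccccc2)cc1 | intermediate
8 | 3-iodophenol | Oc1cccc(I)c1 | starting material
9 | 1-(benzyloxy)-3-iodobenzene | Ic1cccc(OCc2ccccc2)c1 | intermediate
10 | (E)-1-(benzyloxy)-2,4,6-tris[4-(benzyloxy)benzyl]-3-methoxy-5-{2-[5-(benzyloxy)-2-(4-(benzyloxy)benzyl)phenyl]vinyl}benzene | COc1c(Cc2ccc(OCc3ccccc3)cc2)c(OCc2ccccc2)c(Cc2ccc(OCc3ccccc3)cc2)c(/C=C/c2cc(OCc3ccccc3)ccc2Cc2ccc(OCc3ccccc3)cc2)c1Cc1ccc(OCc2ccccc2)cc1 | intermediate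
11 | bleochrin B, 2,4,6-tris(4-hydroxybenzyl)-3-{2-[5-hydroxy-2-(4-hydroxybenzyl)phenyl]ethyl}-5-methoxyphenol | COc1c(Cc2ccc(O)cc2)c(O)c(Cc2ccc(O)cc2)c(CCc2cc(O)ccc2Cc2ccc(O)cc2)c1Cc1ccc(O)cc1 | target

Total step count: 7. Longest linear sequence: 6 steps (steps 1, 2, 3, 4, 6 and 7).

Steps most likely to fail

1. Step 6 (three-component relay). Site control at the palladacycle stage may be lost: a second palladation at C2' would lead to double benzylation or to products that retain norbornene. The arylpalladium species may also be captured by the styrene before the ortho benzylation, or the Heck capture by the hindered styrene may be too slow, so that the benzylated arylpalladium is diverted. The fallback sets out from styrene 7 and comes back at stilbene 10, with ring B assembled beforehand with its benzyl arm in place. Purchased 2-bromo-4-hydroxybenzaldehyde is O-benzylated (BnBr, K2CO3, DMF) to 4-(benzyloxy)-2-bromobenzaldehyde F1. Addition of commercial [4-(benzyloxy)phenyl]magnesium bromide (THF, 0 °C) should give racemic [4-(benzyloxy)-2-bromophenyl][4-(benzyloxy)phenyl]methanol F2. Ionic deoxygenation (Et3SiH, TFA, CH2Cl2, 0 °C) should give 4-(benzyloxy)-1-[4-(benzyloxy)benzyl]-2-bromobenzene F3. An ordinary Mizoroki–Heck reaction of F3 with styrene 7 (Pd(OAc)2, P(o-tol)3, K2CO3, DMF, 110 °C) then gives 10.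

2. Step 2 (threefold Friedel–Crafts benzylation). The third alkylation at the positions next to bromine may stall, and the benzylic cation may condense with the benzyloxyphenyl rings of the donors and of the product. The fallback sets out from phenol 4 and comes back at bromide 6, making the three C–C bonds by cross-coupling in place of electrophilic substitution. Exhaustive iodination of 4 (NIS, 3.3 equiv, cat. TsOH, MeCN) should give 3-bromo-2,4,6-triiodo-5-methoxyphenol F4. O-Benzylation (BnBr, K2CO3, DMF) gives 1-(benzyloxy)-3-bromo-2,4,6-triiodo-5-methoxybenzene F5. Zinc insertion into chloride 2 (Zn dust, LiCl, THF) gives [4-(benzyloxy)benzyl]zinc chloride F6. A threefold Negishi coupling of F5 with F6 (Pd(PPh3)4, THF, 50 °C), selective for the three carbon–iodine bonds over the carbon–bromine bond, should give 6.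

3. Step 4 (Suzuki vinylation). Oxidative addition at the doubly flanked, electron-rich carbon–bromine bond may be sluggish, with competing protodebromination and loss of the vinylboron reagent. The fallback sets out from bromide 6 and comes back at styrene 7. Bromine–lithium exchange (n-BuLi, THF, −78 °C) gives [3-(benzyloxy)-2,4,6-tris(4-(benzyloxy)benzyl)-5-methoxyphenyl]lithium F7. Quenching with DMF gives 3-(benzyloxy)-2,4,6-tris[4-(benzyloxy)benzyl]-5-methoxybenzaldehyde F8. Wittig methylenation (Ph3PCH3Br, KOt-Bu, THF, 0 °C to rt) should give 7.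

Further compounds
F1 | step 6 | 4-(benzyloxy)-2-bromobenzaldehyde | O=Cc1ccc(OCc2ccccc2)cc1Br
F2 | step 6 | [4-(benzyloxy)-2-bromophenyl][4-(benzyloxy)phenyl]methanol (racemic) | OC(c1ccc(OCc2ccccc2)cc1)c1ccc(OCc2ccccc2)cc1Br
F3 | step 6 | 4-(benzyloxy)-1-[4-(benzyloxy)benzyl]-2-bromobenzene | Brc1cc(OCc2ccccc2)ccc1Cc1ccc(OCc2ccccc2)cc1
F4 | step 2 | 3-bromo-2,4,6-triiodo-5-methoxyphenol | COc1c(I)c(O)c(I)c(Br)c1I
F5 | step 2 | 1-(benzyloxy)-3-bromo-2,4,6-triiodo-5-methoxybenzene | COc1c(I)c(OCc2ccccc2)c(I)c(Br)c1I
F6 | step 2 | [4-(benzyloxy)benzyl]zinc chloride | Cl[Zn]Cc1ccc(OCc2ccccc2)cc1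
F7 | step 4 | [3-(benzyloxy)-2,4,6-tris(4-(benzyloxy)benzyl)-5-methoxyphenyl]lithium | COc1c(Cc2ccc(OCc3ccccc3)cc2)c(OCc2ccccc2)c(Cc2ccc(OCc3ccccc3)cc2)c([Li])c1Cc1ccc(OCc2ccccc2)cc1
F8 | step 4 | 3-(benzyloxy)-2,4,6-tris[4-(benzyloxy)benzyl]-5-methoxybenzaldehyde | COc1c(Cc2ccc(OCc3ccccc3)cc2)c(OCc2ccccc2)c(Cc2ccc(OCc3ccccc3)cc2)c(C=O)c1Cc1ccc(OCc2ccccc2)cc1
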